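**Plan**
Cuts: first Cα=Cβ of the enone (Claisen–Schmidt), then CH3–C(O) back to a C7 nitrile. Next come C3a–C7a and C4–C5 of ring A in one operation, and last O1–C7a (SNAr) and the C3–alkyne bond (acetylide plus epoxide).
Enabling feature: ring A and the dihydrofuran share the C3a–C7a edge, so O1–C2–C3 is a three-atom link from the C3 oxygen of a pyridazine to a methoxyalkyne. The alkyne carbons become C3a and C4 (OMe already in place), the diazine carbons become C7a, C7 (nitrile), C6 and C5, and both nitrogens leave as N2.
Forward order: the open chain is joined first. Ring A and the dihydrofuran then close together in one thermal step, ring B arrives last with the aldehyde, and both MOM groups are removed in the final step.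
Stereochemistry: C2 (R), the only stereocentre, comes from hydrolytic kinetic resolution of the terminal epoxide, and its C–O bond is never broken afterwards. The E alkene results from the aldol dehydration.

Key step: step 7

Remark: benzofuran numbering (O1, C2, C3, C3a, C4–C7, C7a) is used for the core, and the sense of the kinetic resolution is assigned by analogy with simple 1,2-epoxyalkanes.

Step 1
Reactants: 1 2-methylbut-3-en-2-ol
Product: 2 rac-2-(oxiran-2-yl)propan-2-ol
Conditions: mCPBA (1.2 equiv), CH2Cl2, 0 °C → rt
Reagents that add atoms: 3-chloroperoxybenzoic acid (mCPBA), O=C(OO)c1cccc(Cl)c1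
Why: Prilezhaev epoxidation of the monosubstituted alkene, helped by hydrogen bonding of the peracid to the allylic hydroxyl, is the established access to this epoxy alcohol, and the stereocentre formed without control is resolved in step 3.

Step 2
Reactants: 2 rac-2-(oxiran-2-yl)propan-2-ol
Product: 3 rac-2-[2-(methoxymethoxy)propan-2-yl]oxirane
Conditions: MOMCl (2 equiv), i-Pr2NEt (3 equiv), CH2Cl2, 0 → 40 °C
Reagents that add atoms: chloromethyl methyl ether (MOMCl), COCCl
Why: MOM ether formation under amine-base conditions avoids the alkoxide that would start a Payne rearrangement, and an acetal, unlike a silyl ether, cannot migrate to the neighbouring secondary alkoxide in step 6.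

Step 3
Reactants: 3 rac-2-[2-(methoxymethoxy)propan-2-yl]oxirane
Product: 4 (R)-2-[2-(methoxymethoxy)propan-2-yl]oxirane
Conditions: (S,S)-(salen)Co(OAc) (1 mol %; salen = N,N'-bis(3,5-di-tert-butylsalicylidene)cyclohexane-1,2-diaminate), H2O (0.55 equiv), THF, 0 °C → rt; distil
Reagents that add atoms: none
Why: Jacobsen hydrolytic kinetic resolution, known to tolerate a quaternary carbon next to the oxirane, should let the (S,S) catalyst hydrolyse the enantiomer shaped like an (R)-1,2-epoxyalkane (here (S)-3, because the oxygenated quaternary carbon outranks the ring CH2), so that (R)-4, the source of C2 of the target, is left and can be distilled from the diol.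

Step 4
Reactants: 5 chloroacetaldehyde dimethyl acetal
Product: 7 methoxyacetylene (kept as a cold THF solution), via sodium methoxyacetylide 6 (not isolated)
Conditions: NaNH2 (3.2 equiv), liq. NH3, −33 °C; evaporate NH3; cold sat. aq NaCl, −70 °C → warm, distil into THF at −78 °C
Reagents that add atoms: none
Why: Base-induced double elimination (MeOH, then HCl) followed by deprotonation is the standard preparation of alkoxyacetylenes from chloroacetals, and isolating 7 free of amine keeps BF3·OEt2 effective in step 5.

Step 5
Reactants: 7 methoxyacetylene; 4 (R)-2-[2-(methoxymethoxy)propan-2-yl]oxirane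
Product: 9 (R)-6-methoxy-2-(methoxymethoxy)-2-methylhex-5-yn-3-ol, via lithium methoxyacetylide 8 (not isolated)
Conditions: 7 (2.5 equiv), n-BuLi (2.4 equiv), THF, −78 °C; BF3·OEt2 (2.4 equiv); 4 (1 equiv), −78 °C; Et3N then sat. aq NaHCO3; Et3N-deactivated silica
Reagents that add atoms: none
Why: Yamaguchi–Hirao alkynylation, precedented for lithium ethoxyacetylide, opens the BF3-activated epoxide by SN2 attack at the unhindered CH2, so the C–O bond at the stereocentre stays intact (R retained), and the basic quench spares the acid-labile ynol ether.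

Step 6
Reactants: 9 (R)-6-methoxy-2-(methoxymethoxy)-2-methylhex-5-yn-3-ol; 10 3-chloropyridazine-4-carbonitrile
Product: 12 3-{[(3R)-6-methoxy-2-(methoxymethoxy)-2-methylhex-5-yn-3-yl]oxy}pyridazine-4-carbonitrile, via sodium alkoxide 11 (not isolated)
Conditions: NaH (1.1 equiv), THF, 0 °C; then 10 (1.05 equiv), 0 °C → rt
Reagents that add atoms: none
Why: Nucleophilic aromatic substitution at diazine C3, activated by the adjacent ring nitrogen and the ortho nitrile, is the known entry to 3-(alkynyloxy)pyridazine-4-carbonitriles and forms O1–C7a without touching the C2–O bond.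

Step 7
Reactants: 12 3-{[(3R)-6-methoxy-2-(methoxymethoxy)-2-methylhex-5-yn-3-yl]oxy}pyridazine-4-carbonitrile
Product: 14 (2R)-4-methoxy-2-[2-(methoxymethoxy)propan-2-yl]-2,3-dihydro-1-benzofuran-7-carbonitrile, via diazabicyclooctatriene adduct 13 (not isolated)
Conditions: PhCl (0.02 M), 2,6-lutidine (0.1 equiv), BHT (5 mol %), sealed tube, Ar, 130 °C
Reagents that add atoms: none
Why: Proposed new method: the diazine, its LUMO lowered by the C4 nitrile, and the electron-rich methoxyalkyne should undergo an intramolecular inverse-electron-demand [4+2] cycloaddition across pyridazine C3 and C6 that forms C3a–C7a and C4–C5, after which adduct 13 expels N2 by retro-[4+2] and delivers the arene at the right oxidation level. The closest known reaction type is the thermal cyclisation of 3-(but-3-ynyloxy)pyridazine-4-carbonitriles bearing terminal alkynes to 2,3-dihydrobenzofuran-7-carbonitriles, together with the intermolecular addition of ynamines to pyridazines; an alkoxy-substituted alkyne has not been shown as the tethered partner. Ring A is closed by the [4+2]/retro-[4+2] pair, whereas the dihydrofuran is closed as a consequence of tethering, since O1, C2 and C3 bridge the new C3a–C7a bond into a five-membered ring. No lasting stereocentre is made, because the two bridgehead centres of 13 disappear on aromatisation whichever face is attacked, and C2 stays R because none of its bonds takes part. Regiochemistry is the selectivity at stake, and a chain of only three atoms cannot reach any alignment other than CH2-bearing alkyne carbon to C3 and OMe-bearing carbon to C6, which is also the polarity-matched one because the nucleophilic β-carbon of the ynol ether meets the diazine carbon ortho to the nitrile. The ynol ether must also outlast the heating, which the absence of a β-hydrogen for retro-ene ketene formation, high dilution and a trace of hindered base against adventitious acid should secure.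

Step 8
Reactants: 14 (2R)-4-methoxy-2-[2-(methoxymethoxy)propan-2-yl]-2,3-dihydro-1-benzofuran-7-carbonitrile
Product: 16 1-{(2R)-4-methoxy-2-[2-(methoxymethoxy)propan-2-yl]-2,3-dihydro-1-benzofuran-7-yl}ethan-1-one, via lithium ketimide 15 (not isolated)
Conditions: MeLi (2.5 equiv), Et2O/THF, −78 → 0 °C; then 1 M aq HCl, THF, 0 °C → rt
Reagents that add atoms: methyllithium, C[Li]; water, O
Why: Organolithium addition to an aryl nitrile stops at the ketimide, which cannot accept a second equivalent, and brief dilute-acid hydrolysis should give the methyl ketone while the MOM ether, which needs stronger acid, remains.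

Step 9
Reactants: 17 4-hydroxybenzaldehyde
Product: 18 4-(methoxymethoxy)benzaldehyde
Conditions: MOMCl (1.3 equiv), i-Pr2NEt (1.5 equiv), CH2Cl2, 0 °C → rt
Reagents that add atoms: chloromethyl methyl ether (MOMCl), COCCl
Why: Standard MOM ether formation masks the phenol, whose phenoxide would otherwise deactivate the aldehyde in the condensation.

Step 10
Reactants: 16 1-{(2R)-4-methoxy-2-[2-(methoxymethoxy)propan-2-yl]-2,3-dihydro-1-benzofuran-7-yl}ethan-1-one; 18 4-(methoxymethoxy)benzaldehyde
Product: 20 (E)-1-{(2R)-4-methoxy-2-[2-(methoxymethoxy)propan-2-yl]-2,3-dihydro-1-benzofuran-7-yl}-3-[4-(methoxymethoxy)phenyl]prop-2-en-1-one, via aldol adduct 19 (not isolated)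
Conditions: KOH (3 equiv), EtOH, rt
Reagents that add atoms: none
Why: In the Claisen–Schmidt condensation the ketone enolate adds to the non-enolisable aldehyde and E1cB loss of water from 19 gives the conjugated enone as the favoured E isomer, while C2 carries no acidic hydrogen and is unaffected.

Step 11
Reactants: 20 (E)-1-{(2R)-4-methoxy-2-[2-(methoxymethoxy)propan-2-yl]-2,3-dihydro-1-benzofuran-7-yl}-3-[4-(methoxymethoxy)phenyl]prop-2-en-1-one
Product: 21 (E)-1-[(2R)-2-(2-hydroxypropan-2-yl)-4-methoxy-2,3-dihydro-1-benzofuran-7-yl]-3-(4-hydroxyphenyl)prop-2-en-1-one (CNP0151779.1)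
Conditions: conc. aq HCl (cat.), MeOH, 45 °C
Reagents that add atoms: none
Why: Acid-catalysed acetal exchange with methanol cleaves the aryl and the tertiary alkyl MOM ethers together, ionisation of the tertiary alcohol is disfavoured by the β-oxygen, and there is no 2'-hydroxyl that could close a flavanone.

**Compound list**
1 | 2-methylbut-3-en-2-ol | CC(C)(O)C=C | starting material
2 | rac-2-(oxiran-2-yl)propan-2-ol | CC(C)(O)C1CO1 | intermediate
3 | rac-2-[2-(methoxymethoxy)propan-2-yl]oxirane | COCOC(C)(C)C1CO1 | intermediate
4 | (R)-2-[2-(methoxymethoxy)propan-2-yl]oxirane | COCOC(C)(C)[C@H]1CO1 | intermediate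
5 | chloroacetaldehyde dimethyl acetal (2-chloro-1,1-dimethoxyethane) | COC(CCl)OC | starting material
6 | sodium methoxyacetylide | [Na+].[C-]#COC | intermediate
7 | methoxyacetylene (methoxyethyne) | COC#C | intermediate
8 | lithium methoxyacetylide | [Li]C#COC | intermediate
9 | (R)-6-methoxy-2-(methoxymethoxy)-2-methylhex-5-yn-3-ol | COC#CC[C@H](C(C)(C)OCOC)O | intermediate
10 | 3-chloropyridazine-4-carbonitrile | N#Cc1ccnnc1Cl | starting material
11 | sodium (3R)-6-methoxy-2-(methoxymethoxy)-2-methylhex-5-yn-3-olate | COC#CC[C@H](C(C)(C)OCOC)[O-].[Na+] | intermediate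
12 | 3-{[(3R)-6-methoxy-2-(methoxymethoxy)-2-methylhex-5-yn-3-yl]oxy}pyridazine-4-carbonitrile | COC#CC[C@H](C(C)(C)OCOC)Oc1nnccc1C#N | intermediate
13 | cycloadduct: 2,3-diazabicyclo[2.2.2]octa-2,5,7-triene with the former pyridazine C3 and C6 as bridgeheads, fused to the new dihydrofuran, C2 R, bridgehead configuration not assigned | O1[C@@H](C(C)(C)OCOC)CC2=C(OC)C3C=C(C#N)C12N=N3 | intermediate
14 | (2R)-4-methoxy-2-[2-(methoxymethoxy)propan-2-yl]-2,3-dihydro-1-benzofuran-7-carbonitrile | COc1ccc(C#N)c2c1C[C@H](C(C)(C)OCOC)O2 | intermediate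
15 | lithium ketimide of 16 (N-lithio methyl ketimine) | COc1ccc(C(C)=N[Li])c2c1C[C@H](C(C)(C)OCOC)O2 | intermediate
16 | 1-{(2R)-4-methoxy-2-[2-(methoxymethoxy)propan-2-yl]-2,3-dihydro-1-benzofuran-7-yl}ethan-1-one | COc1ccc(C(C)=O)c2c1C[C@H](C(C)(C)OCOC)O2 | intermediate
17 | 4-hydroxybenzaldehyde | O=Cc1ccc(O)cc1 | starting material
18 | 4-(methoxymethoxy)benzaldehyde | COCOc1ccc(C=O)cc1 | intermediate
19 | aldol adduct, 3-hydroxy-1-{(2R)-4-methoxy-2-[2-(methoxymethoxy)propan-2-yl]-2,3-dihydro-1-benzofuran-7-yl}-3-[4-(methoxymethoxy)phenyl]propan-1-one (carbinol centre uncontrolled) | COc1ccc(C(=O)CC(O)c2ccc(OCOC)cc2)c2c1C[C@H](C(C)(C)OCOC)O2 | intermediate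
20 | (E)-1-{(2R)-4-methoxy-2-[2-(methoxymethoxy)propan-2-yl]-2,3-dihydro-1-benzofuran-7-yl}-3-[4-(methoxymethoxy)phenyl]prop-2-en-1-one | COc1ccc(C(=O)/C=C/c2ccc(OCOC)cc2)c2c1C[C@H](C(C)(C)OCOC)O2 | intermediate
21 | (E)-1-[(2R)-2-(2-hydroxypropan-2-yl)-4-methoxy-2,3-dihydro-1-benzofuran-7-yl]-3-(4-hydroxyphenyl)prop-2-en-1-one | COc1ccc(C(=O)/C=C/c2ccc(O)cc2)c2c1C[C@H](C(C)(C)O)O2 | target

Total steps: 11. Longest linear sequence: 9 (steps 1, 2, 3, 5, 6, 7, 8, 10, 11).

**Steps most likely to fail**

Step 7. The ynol ether may oligomerise or be hydrated by traces of acid before it reaches the diazine. The methoxy substituent may also slow bonding at C6, so that temperatures are needed at which the chain degrades.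
- The fallback uses known chemistry only, sets out from epoxide 4 and returns at nitrile 14. Ring A is bought instead of built.
- Commercial 2-fluoro-4-methoxybenzonitrile is metalated with TMPMgCl·LiCl (THF, 0 °C) at the position flanked by fluorine and methoxy. This gives (3-cyano-2-fluoro-6-methoxyphenyl)magnesium chloride F1.
- CuI (10 mol %) catalyses the SN2 opening of 4 at its CH2 by F1. This gives (R)-2-fluoro-3-[2-hydroxy-3-(methoxymethoxy)-3-methylbutyl]-4-methoxybenzonitrile F2.
- NaH in DMF closes the dihydrofuran by intramolecular SNAr on the fluoride ortho to the nitrile. This gives 14 with C2 unchanged.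

Step 5. The Lewis acid may hydrate the γ-hydroxy ynol ether or cyclise it to lactone-level material. It may also draw the MOM oxygen into the epoxide opening.
- The fallback sets out from racemic epoxide 3 and acetylide 8 (made from 7) and returns at alcohol 9. It replaces Lewis-acid epoxide opening by SN2 displacement of a triflate.
- Epoxide 3 is resolved with (R,R)-(salen)Co(OAc) and 0.45 equiv H2O, so that the (R)-enantiomer is the one hydrolysed. This gives (R)-3-(methoxymethoxy)-3-methylbutane-1,2-diol F3.
- One-pot treatment with Tf2O/2,6-lutidine (CH2Cl2, −78 °C) and then Et3SiOTf gives (R)-3-(methoxymethoxy)-3-methyl-2-(triethylsilyloxy)butyl trifluoromethanesulfonate F4.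
- Acetylide 8 in THF/DMPU (−78 → −20 °C) displaces the triflate. This gives triethyl{[(3R)-6-methoxy-2-(methoxymethoxy)-2-methylhex-5-yn-3-yl]oxy}silane F5.
- Bu4NF in THF frees 9.

Step 8. Addition may stall because the nitrile is deactivated by the ortho and para oxygen donors, and ring metalation may compete. Slow hydrolysis of the donor-stabilised ketimine may call for acid strong enough to strip the acetal.
- The fallback sets out from nitrile 14 and returns at ketone 16 by a redox detour.
- i-Bu2AlH (toluene, −78 °C) followed by 1 M aq HCl gives (2R)-4-methoxy-2-[2-(methoxymethoxy)propan-2-yl]-2,3-dihydro-1-benzofuran-7-carbaldehyde F6.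
- MeMgBr (THF, 0 °C) gives 1-{(2R)-4-methoxy-2-[2-(methoxymethoxy)propan-2-yl]-2,3-dihydro-1-benzofuran-7-yl}ethan-1-ol F7. It is an inconsequential mixture at the carbinol centre.
- Dess–Martin periodinane (CH2Cl2, NaHCO3) oxidises F7 to 16.

**Further compounds**
F1 | step 7 | (3-cyano-2-fluoro-6-methoxyphenyl)magnesium chloride | COc1ccc(C#N)c(F)c1[Mg]Cl
F2 | step 7 | (R)-2-fluoro-3-[2-hydroxy-3-(methoxymethoxy)-3-methylbutyl]-4-methoxybenzonitrile | COc1ccc(C#N)c(F)c1C[C@H](C(C)(C)OCOC)O
F3 | step 5 | (R)-3-(methoxymethoxy)-3-methylbutane-1,2-diol | COCOC(C)(C)[C@H](O)CO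
F4 | step 5 | (R)-3-(methoxymethoxy)-3-methyl-2-(triethylsilyloxy)butyl trifluoromethanesulfonate | COCOC(C)(C)[C@H](O[Si](CC)(CC)CC)COS(=O)(=O)C(F)(F)F
F5 | step 5 | triethyl{[(3R)-6-methoxy-2-(methoxymethoxy)-2-methylhex-5-yn-3-yl]oxy}silane | COC#CC[C@H](C(C)(C)OCOC)O[Si](CC)(CC)CC
F6 | step 8 | (2R)-4-methoxy-2-[2-(methoxymethoxy)propan-2-yl]-2,3-dihydro-1-benzofuran-7-carbaldehyde | COc1ccc(C=O)c2c1C[C@H](C(C)(C)OCOC)O2
F7 | step 8 | 1-{(2R)-4-methoxy-2-[2-(methoxymethoxy)propan-2-yl]-2,3-dihydro-1-benzofuran-7-yl}ethan-1-ol | COc1ccc(C(C)O)c2c1C[C@H](C(C)(C)OCOC)O2
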